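Z came slowly in alpha, the flask asked about, so I set it beside eta, its neighbour, which had the same feed of X but twice the D.

| flask | X | D | remark | time |
|---|---|---|---|---|
| alpha | 46 mM (fed, over 12 min) | 46 mM | the very flask that is asked about, followed so far |  |
| eta | 46 mM (fed, over 12 min) | 92 mM | run made earlier |  |
| flask | 46 mM (fed, over 12 min) | 46.0 mM |  | 15 min |

| run | time / min | Z / % |
|---|---|---|
| alpha | 2.00 | 2.1 |
| alpha | 4.00 | 8.7 |
| alpha | 6.00 | 16.0 |
| alpha | 8.00 | 24.5 |
| eta | 1.33 | 1.7 |
| eta | 4.00 | 12.7 |
| eta | 6.00 | 22.1 |
| eta | 10.0 | 45.1 |

(each reading ± 0.5 percentage points)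

1. amount of Z in percent of the X charged, at 50 s, 4.0 min and 15 min

At 6.00 min both flasks had received half of the X, yet Z stood at 16.0% in alpha and 22.1% in eta. I divided the logarithm of that Z ratio by the logarithm of the D ratio, which gave the D exponent, the apparent order in D of the Z reading: 0.466. With the feed fixed, an exponent of one means Z follows D in full, and zero means Z ignores it.

At 4.00 min the same reading was 0.546, higher than at 6.00 min. At 6.00 min, X fed and not found as Z stood at 34.0% in alpha and 27.9% in eta, less in eta than in alpha, so I expected Z in eta to stay ahead of Z in alpha by less than the D ratio.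

Dividing eta's 45.1% at 10.0 min by 1.38 put alpha near 32.7% at that time. Carrying on the gain of 8.2 percentage points made since 8.00 min at the same pace gave 53.0% at 15 min. I held this as high, since the feed stops at 12 min, before 15 min.

The forecast gave 0.4%, 8.1% and 50%, suspecting “a modest loss of Z through further reaction with D”. Its last value lies below mine.

The flask gave 0.444%, 8.13% and 51.2%, the last with 43% of the X and 37% of the D still present.

    X + D → Z (k = 0.0588 M⁻¹ s⁻¹)
    X + 2 D → E (k = 0.220 M⁻² s⁻¹)

With twice the X, Z comes to 37.3%, so the forecast's 50% would have been wrong for that flask. Multiplying the flask's 51.2% by the D ratio raised to the exponent 0.466 predicts 70.7% with twice the D, more than the 67.0% that this change gives, so between those two results the exponent reads 0.387.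

The data stem from a simulated flask for an exercise, and the scatter is random.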